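**Retrosynthetic overview**
1. Feature: in the pyran ring (O1–C2–C3–C4–C4a–C8a), C4 is an unsubstituted benzylic CH2 on C4a, which has O1 (on C8a) ortho and the 7-oxygen para, and C2 bears an aryl ring whose 2'-oxygen is ortho to C2. O1/C8a/C4a/C4 is therefore an ortho-quinone methide and C3/C2/aryl a 2-vinylphenol.
2. Key disconnection: C3–C4 and C2–O1, by a chiral-acid-catalysed oxa-[4+2] between a 4-benzyloxy salicyl alcohol carrying the diarylpropyl chain and 4-(benzyloxy)-2-vinylphenol. The pyran is the only ring the route builds and it is closed last.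
3. Salicyl alcohol: CH2OH from ortho-formylation and reduction of a phenol; the chain from a Weinreb amide plus an aryllithium, then ketone deoxygenation; Cα from rhodium-catalysed asymmetric arylation of silyl-protected umbelliferone.
4. End game: methylation of the single free 2'-hydroxyl, then hydrogenolysis of four benzyl ethers.

Key step: step 13

Assumption: the sense of induction of the (R)-bisphosphine in step 2 and of the (R)-phosphoric acid in step 13 is assigned by analogy with related substrates; if a model run shows the opposite sense, the antipodal ligand or acid is used with no other change.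

**Route**

Step 1
Reactants: 1 umbelliferone
Product: 2 7-(triisopropylsilyloxy)-2H-chromen-2-one
Conditions: TIPSCl, imidazole, DMF, rt
Reagents that add atoms: triisopropylsilyl chloride, CC(C)[Si](Cl)(C(C)C)C(C)C
Why: Imidazole-promoted silylation of a phenol gives an ether that is orthogonal to benzyl ethers and a weaker π-donor than an alkyl ether, which should keep the coumarin electrophilic for step 2.

Step 2
Reactants: 2 7-(triisopropylsilyloxy)-2H-chromen-2-one; 3 4-(benzyloxy)phenylboronic acid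
Product: 4 (4R)-4-[4-(benzyloxy)phenyl]-7-(triisopropylsilyloxy)chroman-2-one
Conditions: Rh(acac)(C2H4)2 (3 mol%), (R)-SEGPHOS [(R)-5,5'-bis(diphenylphosphino)-4,4'-bi-1,3-benzodioxole] (3.3 mol%), 3 (excess, in portions), dioxane/H2O 10:1, 60 °C
Reagents that add atoms: none
Why: Rhodium-catalysed asymmetric 1,4-addition of an arylboronic acid to a coumarin (Hayashi–Miyaura reaction), in which the aryl–rhodium species adds across C3=C4 on the face left open by the bisphosphine, so the ligand sets C4 (the later Cα) as R, and water protonates the rhodium enolate.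

Step 3
Reactants: 4 (4R)-4-[4-(benzyloxy)phenyl]-7-(triisopropylsilyloxy)chroman-2-one
Product: 5 (3R)-3-[4-(benzyloxy)phenyl]-3-[2-hydroxy-4-(triisopropylsilyloxy)phenyl]-N-methoxy-N-methylpropanamide
Conditions: MeNH(OMe)·HCl, AlMe3, CH2Cl2, 0 °C to rt; then aqueous work-up
Reagents that add atoms: N,O-dimethylhydroxylamine hydrochloride, CNOC.Cl
Why: Aluminium amide aminolysis of an aryl lactone (Weinreb amide formation) opens the ring and frees the former lactone oxygen as a phenol without touching the stereocentre.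

Step 4
Reactants: 5 (3R)-3-[4-(benzyloxy)phenyl]-3-[2-hydroxy-4-(triisopropylsilyloxy)phenyl]-N-methoxy-N-methylpropanamide
Product: 6 (3R)-3-[4-(benzyloxy)phenyl]-3-[2-(benzyloxy)-4-(triisopropylsilyloxy)phenyl]-N-methoxy-N-methylpropanamide
Conditions: BnBr, K2CO3, DMF, rt
Reagents that add atoms: benzyl bromide, BrCc1ccccc1
Why: Williamson etherification of the only free phenol puts the benzyl group on the oxygen ortho to the diarylmethine (the later 7-hydroxyl), and anhydrous carbonate at room temperature should spare the hindered aryl silyl ether.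

Step 5
Reactants: 7 4-bromo-3-methoxyphenol
Product: 8 4-(benzyloxy)-1-bromo-2-methoxybenzene
Conditions: BnBr, K2CO3, acetone, reflux
Reagents that add atoms: benzyl bromide, BrCc1ccccc1
Why: Williamson etherification of a simple phenol.

Step 6
Reactants: 8 4-(benzyloxy)-1-bromo-2-methoxybenzene; 6 (3R)-3-[4-(benzyloxy)phenyl]-3-[2-(benzyloxy)-4-(triisopropylsilyloxy)phenyl]-N-methoxy-N-methylpropanamide
Product: 10 (3R)-1-[4-(benzyloxy)-2-methoxyphenyl]-3-[4-(benzyloxy)phenyl]-3-[2-(benzyloxy)-4-(triisopropylsilyloxy)phenyl]propan-1-one, via aryllithium 9 (not isolated)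
Conditions: 8 (1.3 equiv), n-BuLi, THF, −78 °C; then 6, −78 to −30 °C; then H2O
Reagents that add atoms: none
Why: Bromine–lithium exchange followed by acylation of the aryllithium with a Weinreb amide (Weinreb ketone synthesis), where the lithium chelate of the tetrahedral adduct stops the addition at the ketone and the β-stereocentre is not acidic enough to be at risk.

Step 7
Reactants: 10 (3R)-1-[4-(benzyloxy)-2-methoxyphenyl]-3-[4-(benzyloxy)phenyl]-3-[2-(benzyloxy)-4-(triisopropylsilyloxy)phenyl]propan-1-one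
Product: 11 {3-(benzyloxy)-4-[(1R)-3-[4-(benzyloxy)-2-methoxyphenyl]-1-[4-(benzyloxy)phenyl]propyl]phenoxy}triisopropylsilane
Conditions: Et3SiH (3 equiv), CF3CO2H (10 equiv), CH2Cl2, 0 °C to rt
Reagents that add atoms: none
Why: Ionic hydrogenation of an aryl ketone, in which the 2-methoxy-4-benzyloxyphenyl group stabilises the benzylic cation that accepts two hydrides in turn, while the neighbouring rings offer only positions meta to their oxygen donors (so indane closure should not compete) and the ortho oxygen is already benzylated and cannot cyclise onto the ketone.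

Step 8
Reactants: 11 {3-(benzyloxy)-4-[(1R)-3-[4-(benzyloxy)-2-methoxyphenyl]-1-[4-(benzyloxy)phenyl]propyl]phenoxy}triisopropylsilane
Product: 12 3-(benzyloxy)-4-[(1R)-3-[4-(benzyloxy)-2-methoxyphenyl]-1-[4-(benzyloxy)phenyl]propyl]phenol
Conditions: Bu4NF, THF, 0 °C; then H2O
Reagents that add atoms: none
Why: Fluoride-mediated cleavage of an aryl silyl ether, which leaves benzyl and methyl ethers intact.

Step 9
Reactants: 12 3-(benzyloxy)-4-[(1R)-3-[4-(benzyloxy)-2-methoxyphenyl]-1-[4-(benzyloxy)phenyl]propyl]phenol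
Product: 13 4-(benzyloxy)-5-[(1R)-3-[4-(benzyloxy)-2-methoxyphenyl]-1-[4-(benzyloxy)phenyl]propyl]-2-hydroxybenzaldehyde
Conditions: MgCl2, Et3N, (CH2O)n, MeCN, reflux; cold dilute HCl work-up
Reagents that add atoms: paraformaldehyde (as formaldehyde), C=O
Why: Magnesium-mediated ortho-formylation of a phenol (Casnati–Skattebøl type) delivers formaldehyde through the magnesium phenoxide only to an ortho position, and the ortho site flanked by the benzyloxy group is blocked, so the formyl group should enter para to the benzyloxy group.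

Step 10
Reactants: 13 4-(benzyloxy)-5-[(1R)-3-[4-(benzyloxy)-2-methoxyphenyl]-1-[4-(benzyloxy)phenyl]propyl]-2-hydroxybenzaldehyde
Product: 14 4-(benzyloxy)-2-hydroxy-5-[(1R)-3-[4-(benzyloxy)-2-methoxyphenyl]-1-[4-(benzyloxy)phenyl]propyl]benzyl alcohol
Conditions: NaBH4, THF/MeOH, 0 °C; neutral aqueous work-up
Reagents that add atoms: none
Why: Borohydride reduction of a salicylaldehyde under basic conditions, which the acid-labile salicyl alcohol tolerates.

Step 11
Reactants: 15 4-(benzyloxy)phenol
Product: 16 5-(benzyloxy)-2-hydroxybenzaldehyde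
Conditions: MgCl2, Et3N, (CH2O)n, MeCN, reflux; dilute HCl work-up
Reagents that add atoms: paraformaldehyde (as formaldehyde), C=O
Why: The same magnesium-mediated ortho-formylation, regiochemically unambiguous here because the two ortho positions are equivalent.

Step 12
Reactants: 16 5-(benzyloxy)-2-hydroxybenzaldehyde
Product: 17 4-(benzyloxy)-2-vinylphenol
Conditions: Ph3PCH3Br (2.5 equiv), KOtBu (2.5 equiv), THF, 0 °C to rt; use promptly, store cold
Reagents that add atoms: methyltriphenylphosphonium bromide, C[P+](c1ccccc1)(c1ccccc1)c1ccccc1.[Br-]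
Why: Wittig methylenation of a salicylaldehyde, in which the excess ylide first deprotonates the phenol and the phenoxide aldehyde is still olefinated.

Step 13
Reactants: 14 4-(benzyloxy)-2-hydroxy-5-[(1R)-3-[4-(benzyloxy)-2-methoxyphenyl]-1-[4-(benzyloxy)phenyl]propyl]benzyl alcohol; 17 4-(benzyloxy)-2-vinylphenol
Product: 19 4-(benzyloxy)-2-[(2S)-7-(benzyloxy)-6-[(1R)-3-[4-(benzyloxy)-2-methoxyphenyl]-1-[4-(benzyloxy)phenyl]propyl]chroman-2-yl]phenol, via ortho-quinone methide 18 (not isolated)
Conditions: (R)-3,3'-bis(2,4,6-triisopropylphenyl)-1,1'-binaphthyl-2,2'-diyl hydrogen phosphate (10 mol%), 3 Å MS, toluene, 0 °C to rt; 17 (2 equiv), 14 added slowly; Et3N quench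
Reagents that add atoms: none
Why: Proposed new method: the phosphoric acid should dehydrate the primary salicyl alcohol 14 to the unsubstituted ortho-quinone methide 18, an ionisation made feasible without a benzylic aryl group by the benzyloxy donor para to the methide carbon, after which the vinyl terminus of 17 attacks the methide CH2 (C3–C4) and the benzylic cation developing at C2, stabilised by the ortho-hydroxyl, is captured by the methide oxygen (C2–O1). The closest known reaction type is the chiral phosphoric acid catalysed inverse-electron-demand oxa-[4+2] of ortho-quinone methides, generated in situ from aryl-substituted secondary ortho-hydroxybenzyl alcohols, with ortho-hydroxystyrenes; leaving the methide carbon unsubstituted is the untested extension. The pyran closes as an asynchronous [4+2] cycloaddition, which in its stepwise limit is a 6-exo-trig attack of the phenolic oxygen on cationic C2. The new C2 stereocentre is set by the catalyst, whose phosphate bridges the methide oxygen and the free ortho-hydroxyl of 17 while its 3,3'-aryl groups shield one face of the styrene, and the existing Cα centre, para to O1, is too remote to interfere. The step needs 2-aryl regiochemistry, which the polarity match of nucleophilic vinyl terminus and electrophilic methide carbon secures, and enantioface selection on the styrene, for which the ortho-hydroxyl of 17 is the binding handle; that hydroxyl is afterwards the only free phenol, which makes step 14 unambiguous.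

Step 14
Reactants: 19 4-(benzyloxy)-2-[(2S)-7-(benzyloxy)-6-[(1R)-3-[4-(benzyloxy)-2-methoxyphenyl]-1-[4-(benzyloxy)phenyl]propyl]chroman-2-yl]phenol
Product: 20 (2S)-7-(benzyloxy)-2-[5-(benzyloxy)-2-methoxyphenyl]-6-[(1R)-3-[4-(benzyloxy)-2-methoxyphenyl]-1-[4-(benzyloxy)phenyl]propyl]chromane
Conditions: MeI, K2CO3, acetone, rt
Reagents that add atoms: iodomethane, CI
Why: Williamson methylation of the single free phenol, run with mild base at room temperature because a 2'-phenoxide could in principle open the pyran by expelling O1 and so scramble C2.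

Step 15
Reactants: 20 (2S)-7-(benzyloxy)-2-[5-(benzyloxy)-2-methoxyphenyl]-6-[(1R)-3-[4-(benzyloxy)-2-methoxyphenyl]-1-[4-(benzyloxy)phenyl]propyl]chromane
Product: 21 4-[(3R)-3-[(2S)-7-hydroxy-2-(5-hydroxy-2-methoxyphenyl)chroman-6-yl]-3-(4-hydroxyphenyl)propyl]-3-methoxyphenol
Conditions: H2 (1 atm), 10% Pd/C, EtOAc/MeOH, rt
Reagents that add atoms: none
Why: Heterogeneous hydrogenolysis of four aryl benzyl ethers, which should be much faster than cleavage of the cyclic benzylic C2–O1 bond and does not affect either stereocentre.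

**Compound list**
1 | umbelliferone (7-hydroxy-2H-chromen-2-one) | O=c1ccc2ccc(O)cc2o1 | starting material
2 | 7-(triisopropylsilyloxy)-2H-chromen-2-one | O=c1ccc2ccc(O[Si](C(C)C)(C(C)C)C(C)C)cc2o1 | intermediate
3 | 4-(benzyloxy)phenylboronic acid | OB(O)c1ccc(OCc2ccccc2)cc1 | starting material
4 | (4R)-4-[4-(benzyloxy)phenyl]-7-(triisopropylsilyloxy)chroman-2-one | O=C1C[C@H](c2ccc(OCc3ccccc3)cc2)c2ccc(O[Si](C(C)C)(C(C)C)C(C)C)cc2O1 | intermediate
5 | (3R)-3-[4-(benzyloxy)phenyl]-3-[2-hydroxy-4-(triisopropylsilyloxy)phenyl]-N-methoxy-N-methylpropanamide | CON(C)C(=O)C[C@H](c1ccc(OCc2ccccc2)cc1)c1ccc(O[Si](C(C)C)(C(C)C)C(C)C)cc1O | intermediate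
6 | (3R)-3-[4-(benzyloxy)phenyl]-3-[2-(benzyloxy)-4-(triisopropylsilyloxy)phenyl]-N-methoxy-N-methylpropanamide | CON(C)C(=O)C[C@H](c1ccc(OCc2ccccc2)cc1)c1ccc(O[Si](C(C)C)(C(C)C)C(C)C)cc1OCc1ccccc1 | intermediate
7 | 4-bromo-3-methoxyphenol | COc1cc(O)ccc1Br | starting material
8 | 4-(benzyloxy)-1-bromo-2-methoxybenzene | COc1cc(OCc2ccccc2)ccc1Br | intermediate
9 | [4-(benzyloxy)-2-methoxyphenyl]lithium | [Li]c1ccc(OCc2ccccc2)cc1OC | intermediate
10 | (3R)-1-[4-(benzyloxy)-2-methoxyphenyl]-3-[4-(benzyloxy)phenyl]-3-[2-(benzyloxy)-4-(triisopropylsilyloxy)phenyl]propan-1-one | COc1cc(OCc2ccccc2)ccc1C(=O)C[C@H](c1ccc(OCc2ccccc2)cc1)c1ccc(O[Si](C(C)C)(C(C)C)C(C)C)cc1OCc1ccccc1 | intermediate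
11 | {3-(benzyloxy)-4-[(1R)-3-[4-(benzyloxy)-2-methoxyphenyl]-1-[4-(benzyloxy)phenyl]propyl]phenoxy}triisopropylsilane | COc1cc(OCc2ccccc2)ccc1CC[C@H](c1ccc(OCc2ccccc2)cc1)c1ccc(O[Si](C(C)C)(C(C)C)C(C)C)cc1OCc1ccccc1 | intermediate
12 | 3-(benzyloxy)-4-[(1R)-3-[4-(benzyloxy)-2-methoxyphenyl]-1-[4-(benzyloxy)phenyl]propyl]phenol | COc1cc(OCc2ccccc2)ccc1CC[C@H](c1ccc(OCc2ccccc2)cc1)c1ccc(O)cc1OCc1ccccc1 | intermediate
13 | 4-(benzyloxy)-5-[(1R)-3-[4-(benzyloxy)-2-methoxyphenyl]-1-[4-(benzyloxy)phenyl]propyl]-2-hydroxybenzaldehyde | COc1cc(OCc2ccccc2)ccc1CC[C@H](c1ccc(OCc2ccccc2)cc1)c1cc(C=O)c(O)cc1OCc1ccccc1 | intermediate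
14 | 4-(benzyloxy)-2-hydroxy-5-[(1R)-3-[4-(benzyloxy)-2-methoxyphenyl]-1-[4-(benzyloxy)phenyl]propyl]benzyl alcohol | COc1cc(OCc2ccccc2)ccc1CC[C@H](c1ccc(OCc2ccccc2)cc1)c1cc(CO)c(O)cc1OCc1ccccc1 | intermediate
15 | 4-(benzyloxy)phenol | Oc1ccc(OCc2ccccc2)cc1 | starting material
16 | 5-(benzyloxy)-2-hydroxybenzaldehyde | O=Cc1cc(OCc2ccccc2)ccc1O | intermediate
17 | 4-(benzyloxy)-2-vinylphenol | C=Cc1cc(OCc2ccccc2)ccc1O | intermediate
18 | 3-(benzyloxy)-4-[(1R)-3-[4-(benzyloxy)-2-methoxyphenyl]-1-[4-(benzyloxy)phenyl]propyl]-6-methylidenecyclohexa-2,4-dien-1-one (ortho-quinone methide) | COc1cc(OCc2ccccc2)ccc1CC[C@H](c1ccc(OCc2ccccc2)cc1)C1=CC(=C)C(=O)C=C1OCc1ccccc1 | intermediate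
19 | 4-(benzyloxy)-2-[(2S)-7-(benzyloxy)-6-[(1R)-3-[4-(benzyloxy)-2-methoxyphenyl]-1-[4-(benzyloxy)phenyl]propyl]chroman-2-yl]phenol | COc1cc(OCc2ccccc2)ccc1CC[C@H](c1ccc(OCc2ccccc2)cc1)c1cc2c(cc1OCc1ccccc1)O[C@H](c1cc(OCc3ccccc3)ccc1O)CC2 | intermediate
20 | (2S)-7-(benzyloxy)-2-[5-(benzyloxy)-2-methoxyphenyl]-6-[(1R)-3-[4-(benzyloxy)-2-methoxyphenyl]-1-[4-(benzyloxy)phenyl]propyl]chromane | COc1cc(OCc2ccccc2)ccc1CC[C@H](c1ccc(OCc2ccccc2)cc1)c1cc2c(cc1OCc1ccccc1)O[C@H](c1cc(OCc3ccccc3)ccc1OC)CC2 | intermediate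
21 | 4-[(3R)-3-[(2S)-7-hydroxy-2-(5-hydroxy-2-methoxyphenyl)chroman-6-yl]-3-(4-hydroxyphenyl)propyl]-3-methoxyphenol | COc1cc(O)ccc1CC[C@H](c1ccc(O)cc1)c1cc2c(cc1O)O[C@H](c1cc(O)ccc1OC)CC2 | target

**Step count**
Total: 15 steps. Longest linear sequence: 12 steps from umbelliferone (steps 1–4, 6–10, 13–15).

**Steps most likely to fail**

Step 13 (proposed new method). The primary alcohol may ionise too slowly with this acid, and the unhindered methide may be consumed by O- or C-benzylation of phenols in the flask (oligomerisation). The vinylphenol may dimerise under acid, and facial selection on the styrene may be incomplete, giving C2 epimers that are hard to separate because the second centre is remote. A more acidic N-triflyl phosphoramide on the same backbone is the first adjustment inside the strategy.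
The fallback uses known chemistry and sets out from aldehyde 13. Commercial 2',5'-dihydroxyacetophenone is benzylated at the non-chelated 5-hydroxyl (BnBr, K2CO3, acetone) to 1-[5-(benzyloxy)-2-hydroxyphenyl]ethanone F1 and methylated (MeI, K2CO3, DMF) to 1-[5-(benzyloxy)-2-methoxyphenyl]ethanone F2. Claisen–Schmidt condensation of 13 with F2 (KOH, EtOH) should give the (E)-2-hydroxychalcone F3. Hydrogenation of the alkene with RhCl(PPh3)3 and H2, which spares benzyl ethers, gives the dihydrochalcone F4. Corey–Bakshi–Shibata reduction ((S)-2-methyl-CBS-oxazaborolidine, excess BH3·SMe2, because the phenol consumes hydride) gives the (R)-carbinol F5. Intramolecular Mitsunobu etherification (PPh3, DIAD, THF, 0 °C) closes the pyran with inversion and comes back to the route at 20, so steps 10 to 14 are bypassed.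

Step 2. The donor-substituted coumarin may insert too slowly into the aryl–rhodium bond, so that protodeboronation of 3 consumes the boronic acid and conversion stalls.
The fallback sets the stereocentre on an acyclic acceptor and sets out from boronic acid 3 and commercial 2,4-dihydroxybenzaldehyde (O=Cc1ccc(O)cc1O). Selective silylation of the non-chelated 4-hydroxyl (TIPSCl, Et3N, CH2Cl2, 0 °C) gives 2-hydroxy-4-(triisopropylsilyloxy)benzaldehyde F6. Wittig olefination with the stabilised ylide Ph3P=CHC(O)N(OMe)Me (toluene, 80 °C) gives (E)-3-[2-hydroxy-4-(triisopropylsilyloxy)phenyl]-N-methoxy-N-methylprop-2-enamide F7, and benzylation (BnBr, K2CO3, DMF, rt) gives (E)-3-[2-(benzyloxy)-4-(triisopropylsilyloxy)phenyl]-N-methoxy-N-methylprop-2-enamide F8. Rhodium/chiral diene catalysed asymmetric 1,4-addition of 3 to F8 ([RhCl(C2H4)2]2, an enantiopure 2,5-diphenylbicyclo[2.2.2]octa-2,5-diene, aq. KOH, dioxane, 30–50 °C), an established reaction of unsaturated Weinreb amides, comes back to the route at 6, so steps 1 to 4 are not needed.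

Step 7. The benzylic cation may react other than by hydride capture (ring closure onto a neighbouring arene, elimination), and the strong acid may cause loss or migration of a benzyl or silyl group.
The fallback avoids cationic intermediates and sets out from ketone 10. Condensation with TsNHNH2 (EtOH, 60 °C) gives the tosylhydrazone F9. Reduction with catecholborane (CHCl3, 0 °C), then NaOAc·3H2O at reflux, expels sulfinate and nitrogen from the diazene and comes back to the route at 11.

**Further compounds**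
F1 | step 13 | 1-[5-(benzyloxy)-2-hydroxyphenyl]ethanone | CC(=O)c1cc(OCc2ccccc2)ccc1O
F2 | step 13 | 1-[5-(benzyloxy)-2-methoxyphenyl]ethanone | COc1ccc(OCc2ccccc2)cc1C(C)=O
F3 | step 13 | (E)-3-{4-(benzyloxy)-5-[(1R)-3-[4-(benzyloxy)-2-methoxyphenyl]-1-[4-(benzyloxy)phenyl]propyl]-2-hydroxyphenyl}-1-[5-(benzyloxy)-2-methoxyphenyl]prop-2-en-1-one | COc1cc(OCc2ccccc2)ccc1CC[C@H](c1ccc(OCc2ccccc2)cc1)c1cc(/C=C/C(=O)c2cc(OCc3ccccc3)ccc2OC)c(O)cc1OCc1ccccc1
F4 | step 13 | 3-{4-(benzyloxy)-5-[(1R)-3-[4-(benzyloxy)-2-methoxyphenyl]-1-[4-(benzyloxy)phenyl]propyl]-2-hydroxyphenyl}-1-[5-(benzyloxy)-2-methoxyphenyl]propan-1-one | COc1cc(OCc2ccccc2)ccc1CC[C@H](c1ccc(OCc2ccccc2)cc1)c1cc(CCC(=O)c2cc(OCc3ccccc3)ccc2OC)c(O)cc1OCc1ccccc1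
F5 | step 13 | 5-(benzyloxy)-4-[(1R)-3-[4-(benzyloxy)-2-methoxyphenyl]-1-[4-(benzyloxy)phenyl]propyl]-2-[(3R)-3-[5-(benzyloxy)-2-methoxyphenyl]-3-hydroxypropyl]phenol | COc1cc(OCc2ccccc2)ccc1CC[C@H](c1ccc(OCc2ccccc2)cc1)c1cc(CC[C@@H](O)c2cc(OCc3ccccc3)ccc2OC)c(O)cc1OCc1ccccc1
F6 | step 2 | 2-hydroxy-4-(triisopropylsilyloxy)benzaldehyde | O=Cc1ccc(O[Si](C(C)C)(C(C)C)C(C)C)cc1O
F7 | step 2 | (E)-3-[2-hydroxy-4-(triisopropylsilyloxy)phenyl]-N-methoxy-N-methylprop-2-enamide | CON(C)C(=O)/C=C/c1ccc(O[Si](C(C)C)(C(C)C)C(C)C)cc1O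
F8 | step 2 | (E)-3-[2-(benzyloxy)-4-(triisopropylsilyloxy)phenyl]-N-methoxy-N-methylprop-2-enamide | CON(C)C(=O)/C=C/c1ccc(O[Si](C(C)C)(C(C)C)C(C)C)cc1OCc1ccccc1
F9 | step 7 | 4-methylbenzenesulfonohydrazone of ketone 10 | COc1cc(OCc2ccccc2)ccc1C(=NNS(=O)(=O)c1ccc(C)cc1)C[C@H](c1ccc(OCc2ccccc2)cc1)c1ccc(O[Si](C(C)C)(C(C)C)C(C)C)cc1OCc1ccccc1
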